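**Retrosynthetic overview**
1. The target acid comes from its methyl ester by a chemoselective saponification (last step).
2. The spiro-dihydrofuran is opened at two bonds: CH2–C(tropone), made by adding an epoxide-derived primary β-hydroxyalkyl radical to a C–H position of a methoxytropone, and O–C(tropone), made by vinylogous ester exchange.
3. The spiro-epoxide comes from an exocyclic alkene, and that from a 2,2,3,6-tetrasubstituted cyclohexanone built on 2-methylcyclohex-2-en-1-one (asymmetric conjugate addition, Michael addition, Mukaiyama hydration, methylation with kinetic protonation).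
4. The tropone comes from an oxyallyl (4+3) cycloaddition/fragmentation of a dibromo β-keto ester with 2-bromo-5-methylfuran, followed by O-methylation.
5. Ring order: the cyclohexane ring is present from the start; the seven-membered ring is formed by the (4+3) reaction in the second fragment; the dihydrofuran (spiro ring) is formed last.

Assumption: the target is taken as the open hydroxy acid as drawn (no lactone), and 2-bromo-5-methylfuran and isopropenylmagnesium bromide solution are purchased.

**Step 1**
Reactants: 1 methyl 3-oxobutanoate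
Product: 2 methyl 3-oxopentanoate
Conditions: NaH, THF, 0 °C; n-BuLi, 0 °C; MeI, 0 °C → rt; then 1 M HCl
Reagents that add atoms: iodomethane, CI
Why: Huckin–Weiler dianion alkylation: the terminal carbanion of the acetoacetate dianion is the more nucleophilic site and is methylated selectively, no stereocentre being formed.

**Step 2**
Reactants: 2 methyl 3-oxopentanoate
Product: 3 methyl 2,4-dibromo-3-oxopentanoate
Conditions: Br2 (2 equiv), CH2Cl2, 0 °C → rt
Reagents that add atoms: bromine, BrBr
Why: Acid-autocatalysed α-bromination through the enols, the first bromine entering at the doubly activated C2 and the second at the ketone α′-carbon C4 under HBr equilibration; the two stereocentres form without control and are both destroyed in step 3.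

**Step 3**
Reactants: 3 methyl 2,4-dibromo-3-oxopentanoate; 4 2-bromo-5-methylfuran
Product: 6 methyl 5-hydroxy-2,6-dimethyl-7-oxocyclohepta-1,3,5-triene-1-carboxylate, via bromo-bridged cycloadduct 5 (not isolated)
Conditions: Zn–Cu couple, THF, −10 °C → rt; then Et3N, rt
Reagents that add atoms: none
Why: Proposed new method: the zinc oxyallyl cation from 3 (enolate character on the ester-bearing terminus, cationic character on the methyl-bearing terminus) should add to the 2,5-disubstituted furan in a stepwise (4+3) cycloaddition, its cationic carbon bonding to the bromine-bearing furan carbon (the resulting oxocarbenium ion is stabilised by the furan methyl) and the enolate carbon closing onto the methyl-bearing carbon, after which Et3N deprotonates the β-keto ester, the oxygen bridge opens by E1cB elimination and the released α-bromo alkoxide expels bromide to give the 1,3-diketone that enolises to the aromatic hydroxytropone, so that no oxidation step is needed and all stereocentres of 5 disappear; the closest known reaction types are the Noyori–Hoffmann reductive (4+3) cycloaddition of α,α′-dibromo ketones with furans and the base-induced opening of 8-oxabicyclo[3.2.1]oct-6-en-3-ones to tropones.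

**Step 4**
Reactants: 6 methyl 5-hydroxy-2,6-dimethyl-7-oxocyclohepta-1,3,5-triene-1-carboxylate
Product: 7 methyl 5-methoxy-2,6-dimethyl-7-oxocyclohepta-1,3,5-triene-1-carboxylate
Conditions: MeI, K2CO3, acetone, rt
Reagents that add atoms: iodomethane, CI
Why: Williamson-type O-methylation of the vinylogous acid, selective for the oxygen remote from the ester because the ester-flanked oxygen is held in a potassium chelate and is more hindered (compare 4-O-alkylation of 2,4-dihydroxybenzoates); no stereocentre is involved.

**Step 5**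
Reactants: 8 2-methylcyclohex-2-en-1-one; 9 isopropenylmagnesium bromide
Product: 10 (3S)-2-methyl-3-(prop-1-en-2-yl)cyclohexan-1-one (mixture of C2 epimers)
Conditions: CuBr·SMe2 (5 mol %), (R,S)-Josiphos, (C5H5)Fe[C5H3(PPh2)CH(CH3)PCy2] (6 mol %), t-BuOMe, −75 °C; then 1 M HCl
Reagents that add atoms: none
Why: Copper-catalysed asymmetric conjugate addition of a Grignard reagent (Feringa type): the chiral copper–diphosphine complex transfers the alkenyl group to one face of the enone and sets C3 (S), the ligand antipode being used if the first run shows the opposite sense, while C2 is protonated unselectively and is re-formed in step 6.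

**Step 6**
Reactants: 10 (3S)-2-methyl-3-(prop-1-en-2-yl)cyclohexan-1-one; 11 methyl prop-2-enoate
Product: 12 methyl 3-[(1R,6R)-1-methyl-2-oxo-6-(prop-1-en-2-yl)cyclohexyl]propanoate
Conditions: KOt-Bu (0.15 equiv), t-BuOH/THF, 0 °C → rt
Reagents that add atoms: none
Why: Base-catalysed Michael addition through the thermodynamic, more substituted enolate, in which the acrylate approaches anti to the neighbouring isopropenyl group so that the new quaternary centre (1R) carries the chain trans and the methyl cis to that group, as in Robinson annulations of 2,3-dialkylcyclohexanones.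

**Step 7**
Reactants: 12 methyl 3-[(1R,6R)-1-methyl-2-oxo-6-(prop-1-en-2-yl)cyclohexyl]propanoate
Product: 13 methyl 3-[(1R,2S)-2-(2-hydroxypropan-2-yl)-1-methyl-6-oxocyclohexyl]propanoate
Conditions: Co(acac)2 (20 mol %), PhSiH3, O2 (1 atm), THF/i-PrOH, rt
Reagents that add atoms: dioxygen, O=O
Why: Mukaiyama hydration: hydrogen-atom transfer from a cobalt hydride to the 1,1-disubstituted alkene gives the tertiary radical, which is trapped by O2 and reduced to the Markovnikov tertiary alcohol while ketone and ester stay untouched; no stereocentre is formed.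

**Step 8**
Reactants: 13 methyl 3-[(1R,2S)-2-(2-hydroxypropan-2-yl)-1-methyl-6-oxocyclohexyl]propanoate
Product: 15 methyl 3-[(1R,3R,6S)-6-(2-hydroxypropan-2-yl)-1,3-dimethyl-2-oxocyclohexyl]propanoate, via trans-dimethyl ketone 14 (not isolated)
Conditions: LiN(i-Pr)2 (2.2 equiv), THF, −78 °C; MeI, −78 → −30 °C; LiN(i-Pr)2 (1.5 equiv), −78 → −30 °C; AcOH/THF, −78 °C
Reagents that add atoms: iodomethane, CI
Why: Enolate methylation (only one side can enolise) followed by re-enolisation and kinetic C-protonation, which occurs on the enolate face opposite the axial C1 methyl in the chair held by the equatorial 2-(lithiooxy)propan-2-yl group and so leaves the C3 methyl cis to the C1 methyl (3R), the sense known from kinetic protonation of 2-alkyl-3-keto steroid enolates next to an angular methyl.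

**Step 9**
Reactants: 15 methyl 3-[(1R,3R,6S)-6-(2-hydroxypropan-2-yl)-1,3-dimethyl-2-oxocyclohexyl]propanoate
Product: 16 methyl 3-[(1R,3R,6S)-6-(2-hydroxypropan-2-yl)-1,3-dimethyl-2-methylidenecyclohexyl]propanoate
Conditions: Zn, CH2Br2, TiCl4, THF/CH2Cl2, 0 °C → rt
Reagents that add atoms: dibromomethane, BrCBr
Why: Takai–Lombardo methylenation: the non-basic zinc–titanium gem-dimetallic reagent converts the hindered, epimerisable ketone into the exocyclic alkene without touching the α-stereocentre, the ester or the free alcohol; no new stereocentre is formed.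

**Step 10**
Reactants: 16 methyl 3-[(1R,3R,6S)-6-(2-hydroxypropan-2-yl)-1,3-dimethyl-2-methylidenecyclohexyl]propanoate
Product: 17 methyl 3-[(3S,4R,5S,8R)-5-(2-hydroxypropan-2-yl)-4,8-dimethyl-1-oxaspiro[2.5]octan-4-yl]propanoate
Conditions: DMDO, acetone, 0 °C
Reagents that add atoms: dimethyldioxirane, CC1(C)OO1
Why: Electrophilic epoxidation with a dioxirane, the oxygen being delivered to the alkene face opposite the two flanking ring methyls so that it ends up cis to the propanoate chain (3S spiro centre), under neutral conditions that keep the acid-sensitive 2,2-disubstituted epoxide intact.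

**Step 11** (key step)
Reactants: 17 methyl 3-[(3S,4R,5S,8R)-5-(2-hydroxypropan-2-yl)-4,8-dimethyl-1-oxaspiro[2.5]octan-4-yl]propanoate; 7 methyl 5-methoxy-2,6-dimethyl-7-oxocyclohepta-1,3,5-triene-1-carboxylate
Product: 20 methyl (2S,2'R,3'S,6'R)-3'-(2-hydroxypropan-2-yl)-2'-(3-methoxy-3-oxopropyl)-2',5,6',8-tetramethyl-7-oxo-3,7-dihydrospiro[cyclohepta[b]furan-2,1'-cyclohexane]-6-carboxylate, via iodohydrin 18 (not isolated), via hydroxyalkyl tropone 19 (not isolated)
Conditions: Co(dmgH)2(py)Cl (10 mol %), NaBH4 (10 mol %), LiI (20 mol %), i-Pr2NEt (20 mol %), 7 (1.5 equiv), MeCN/MeOH, blue LEDs, rt → 40 °C; then CSA (20 mol %), PhMe, 40 °C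
Reagents that add atoms: none
Why: Proposed new method: catalytic iodide opens the epoxide at its CH2 carbon (SN2, so the C–O stereocentre made in step 10 is untouched) to an iodohydrin, monovalent cobalt (from the cobaloxime and NaBH4) turns the C–I bond into a primary β-hydroxyalkyl radical on irradiation of the alkylcobalt, this nucleophilic radical adds to C4 of 7 (the unsubstituted δ-terminus of the dienyl unit C1=C2–C3=C4 activated by ketone and ester, giving a radical stabilised at C1), divalent cobalt abstracts the C4 hydrogen to restore the tropone and the cobalt hydride is deprotonated by the amine back to monovalent cobalt, and CSA then closes the dihydrofuran by intramolecular vinylogous transesterification at C5 with loss of methanol and retention at the carbinol carbon; the closest known reaction types are the cobaloxime-catalysed visible-light alkyl-Heck coupling of alkyl iodides, the iodide-co-catalysed linear-selective reductive coupling of epoxides, Minisci-type alkylation and acid-catalysed vinylogous ester exchange.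

**Step 12**
Reactants: 20 methyl (2S,2'R,3'S,6'R)-3'-(2-hydroxypropan-2-yl)-2'-(3-methoxy-3-oxopropyl)-2',5,6',8-tetramethyl-7-oxo-3,7-dihydrospiro[cyclohepta[b]furan-2,1'-cyclohexane]-6-carboxylate
Product: 21 3-[(2S,2'R,3'S,6'R)-3'-(2-hydroxypropan-2-yl)-6-(methoxycarbonyl)-2',5,6',8-tetramethyl-7-oxo-3,7-dihydrospiro[cyclohepta[b]furan-2,1'-cyclohexan]-2'-yl]propanoic acid
Conditions: LiOH·H2O (1.5 equiv), THF/H2O, 0 °C; then 1 M HCl
Reagents that add atoms: lithium hydroxide, [Li+].[OH-]
Why: Saponification that is chemoselective for the unhindered aliphatic methyl ester, since the ring ester is flanked by a ring methyl and the ring carbonyl and is conjugated with the electron-rich alkoxytropone; no stereocentre is touched.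

**Compound list**
1 | methyl 3-oxobutanoate (methyl acetoacetate) | CC(=O)CC(=O)OC | starting material
2 | methyl 3-oxopentanoate | CCC(=O)CC(=O)OC | intermediate
3 | methyl 2,4-dibromo-3-oxopentanoate (diastereomer mixture) | CC(Br)C(=O)C(Br)C(=O)OC | intermediate
4 | 2-bromo-5-methylfuran | Cc1ccc(Br)o1 | starting material
5 | methyl 5-bromo-1,4-dimethyl-3-oxo-8-oxabicyclo[3.2.1]oct-6-ene-2-carboxylate (racemic stereoisomer mixture) | COC(=O)C1C(=O)C(C)C2(Br)C=CC1(C)O2 | intermediate (not isolated)
6 | methyl 5-hydroxy-2,6-dimethyl-7-oxocyclohepta-1,3,5-triene-1-carboxylate | COC(=O)c1c(C)ccc(O)c(C)c1=O | intermediate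
7 | methyl 5-methoxy-2,6-dimethyl-7-oxocyclohepta-1,3,5-triene-1-carboxylate | COC(=O)c1c(C)ccc(OC)c(C)c1=O | intermediate
8 | 2-methylcyclohex-2-en-1-one | CC1=CCCCC1=O | starting material
9 | isopropenylmagnesium bromide | CC(=C)[Mg]Br | starting material
10 | (3S)-2-methyl-3-(prop-1-en-2-yl)cyclohexan-1-one (C2 epimer mixture) | O=C1CCC[C@H](C(C)=C)C1C | intermediate
11 | methyl prop-2-enoate (methyl acrylate) | C=CC(=O)OC | starting material
12 | methyl 3-[(1R,6R)-1-methyl-2-oxo-6-(prop-1-en-2-yl)cyclohexyl]propanoate | O=C1CCC[C@H](C(C)=C)[C@@]1(C)CCC(=O)OC | intermediate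
13 | methyl 3-[(1R,2S)-2-(2-hydroxypropan-2-yl)-1-methyl-6-oxocyclohexyl]propanoate | O=C1CCC[C@H](C(C)(C)O)[C@@]1(C)CCC(=O)OC | intermediate
14 | methyl 3-[(1R,3S,6S)-6-(2-hydroxypropan-2-yl)-1,3-dimethyl-2-oxocyclohexyl]propanoate | O=C1[C@@H](C)CC[C@H](C(C)(C)O)[C@@]1(C)CCC(=O)OC | intermediate (not isolated)
15 | methyl 3-[(1R,3R,6S)-6-(2-hydroxypropan-2-yl)-1,3-dimethyl-2-oxocyclohexyl]propanoate | O=C1[C@H](C)CC[C@H](C(C)(C)O)[C@@]1(C)CCC(=O)OC | intermediate
16 | methyl 3-[(1R,3R,6S)-6-(2-hydroxypropan-2-yl)-1,3-dimethyl-2-methylidenecyclohexyl]propanoate | C=C1[C@H](C)CC[C@H](C(C)(C)O)[C@@]1(C)CCC(=O)OC | intermediate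
17 | methyl 3-[(3S,4R,5S,8R)-5-(2-hydroxypropan-2-yl)-4,8-dimethyl-1-oxaspiro[2.5]octan-4-yl]propanoate | C1O[C@]12[C@H](C)CC[C@H](C(C)(C)O)[C@@]2(C)CCC(=O)OC | intermediate
18 | methyl 3-[(1R,2S,3R,6S)-2-hydroxy-6-(2-hydroxypropan-2-yl)-2-(iodomethyl)-1,3-dimethylcyclohexyl]propanoate | IC[C@]1(O)[C@H](C)CC[C@H](C(C)(C)O)[C@@]1(C)CCC(=O)OC | intermediate (not isolated)
19 | methyl 4-{[(1S,2R,3S,6R)-1-hydroxy-3-(2-hydroxypropan-2-yl)-2-(3-methoxy-3-oxopropyl)-2,6-dimethylcyclohexyl]methyl}-5-methoxy-2,6-dimethyl-7-oxocyclohepta-1,3,5-triene-1-carboxylate | COC(=O)c1c(C)cc(C[C@]2(O)[C@H](C)CC[C@H](C(C)(C)O)[C@@]2(C)CCC(=O)OC)c(OC)c(C)c1=O | intermediate (not isolated)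
20 | methyl (2S,2'R,3'S,6'R)-3'-(2-hydroxypropan-2-yl)-2'-(3-methoxy-3-oxopropyl)-2',5,6',8-tetramethyl-7-oxo-3,7-dihydrospiro[cyclohepta[b]furan-2,1'-cyclohexane]-6-carboxylate | COC(=O)c1c(C)cc2c(c(C)c1=O)O[C@@]1(C2)[C@H](C)CC[C@H](C(C)(C)O)[C@@]1(C)CCC(=O)OC | intermediate
21 | 3-[(2S,2'R,3'S,6'R)-3'-(2-hydroxypropan-2-yl)-6-(methoxycarbonyl)-2',5,6',8-tetramethyl-7-oxo-3,7-dihydrospiro[cyclohepta[b]furan-2,1'-cyclohexan]-2'-yl]propanoic acid (CNP0448476.4) | COC(=O)c1c(C)cc2c(c(C)c1=O)O[C@@]1(C2)[C@H](C)CC[C@H](C(C)(C)O)[C@@]1(C)CCC(=O)O | target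

**Step count and risks**
Total step count: 12. Longest linear sequence: 8 steps (steps 5 to 12, from 8 to 21); the tropone branch (steps 1 to 4) joins in step 11.

The three steps most likely to fail:

Step 11. The risks are slow iodide opening of the hindered epoxide, addition of the radical at C3 instead of C4 of the tropone, loss of the radical by 1,5-hydrogen transfer from the propanoate chain, and poor cobalt turnover. Fallback: setting out from 17, the epoxide is opened at CH2 with PhSeNa ((PhSe)2, NaBH4, EtOH) to methyl 3-[(1R,2S,3R,6S)-2-hydroxy-6-(2-hydroxypropan-2-yl)-1,3-dimethyl-2-[(phenylselanyl)methyl]cyclohexyl]propanoate F1. Its radical ((Me3Si)3SiH, AIBN, PhH, 80 °C) is added reductively (Giese addition) to 7 to give methyl 4-{[(1S,2R,3S,6R)-1-hydroxy-3-(2-hydroxypropan-2-yl)-2-(3-methoxy-3-oxopropyl)-2,6-dimethylcyclohexyl]methyl}-5-methoxy-2,6-dimethyl-7-oxocyclohepta-2,5-diene-1-carboxylate F2. Dehydrogenation with DDQ brings the sequence back to the route at 19, which is closed with CSA to 20 as before. This replaces the redox-neutral catalytic C–H alkylation by a stoichiometric reductive conjugate addition from an isolated radical precursor and a separate re-aromatisation.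

Step 8. The risks are an incomplete second enolisation and a protonation that follows the other chair and returns the more stable trans epimer 14. Fallback: setting out from 13, α-methylenation ((CH2O)n, N-methylanilinium trifluoroacetate, THF, reflux) gives methyl 3-[(1R,6S)-6-(2-hydroxypropan-2-yl)-1-methyl-3-methylidene-2-oxocyclohexyl]propanoate F3. Homogeneous hydrogenation (H2, RhCl(PPh3)3, PhH) then delivers hydrogen to the exocyclic alkene from the face away from the C1 methyl, without epimerising conditions, and comes back to the route at 15. The stereocentre is then made by metal-hydride delivery to an alkene instead of by proton transfer to an enolate.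

Step 3. The risks are low reactivity of the ester-stabilised oxyallyl cation towards the bromofuran and premature decomposition of the bromofuran. Fallback: setting out from 3, the cycloaddition is run with 2-methylfuran F4 (Zn–Cu couple, THF) to give methyl 1,4-dimethyl-3-oxo-8-oxabicyclo[3.2.1]oct-6-ene-2-carboxylate F5. The oxygen bridge is opened with LiN(SiMe3)2 (THF, −78 → 0 °C, AcOH quench) to methyl 5-hydroxy-2,6-dimethyl-7-oxocyclohepta-1,3-diene-1-carboxylate F6. MnO2 (CH2Cl2, rt) oxidises the allylic alcohol to the diketone, which enolises, so the sequence comes back to the route at 6. The oxidation level is then reached by a separate alcohol oxidation instead of by loss of bromide.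

**Further compounds**
F1 | step 11 | methyl 3-[(1R,2S,3R,6S)-2-hydroxy-6-(2-hydroxypropan-2-yl)-1,3-dimethyl-2-[(phenylselanyl)methyl]cyclohexyl]propanoate | c1ccccc1[Se]C[C@]2(O)[C@H](C)CC[C@H](C(C)(C)O)[C@@]2(C)CCC(=O)OC
F2 | step 11 | methyl 4-{[(1S,2R,3S,6R)-1-hydroxy-3-(2-hydroxypropan-2-yl)-2-(3-methoxy-3-oxopropyl)-2,6-dimethylcyclohexyl]methyl}-5-methoxy-2,6-dimethyl-7-oxocyclohepta-2,5-diene-1-carboxylate (mixture at the two new ring centres) | COC(=O)C1C(C)=CC(C[C@]2(O)[C@H](C)CC[C@H](C(C)(C)O)[C@@]2(C)CCC(=O)OC)C(OC)=C(C)C1=O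
F3 | step 8 | methyl 3-[(1R,6S)-6-(2-hydroxypropan-2-yl)-1-methyl-3-methylidene-2-oxocyclohexyl]propanoate | O=C1C(=C)CC[C@H](C(C)(C)O)[C@@]1(C)CCC(=O)OC
F4 | step 3 | 2-methylfuran | Cc1ccco1
F5 | step 3 | methyl 1,4-dimethyl-3-oxo-8-oxabicyclo[3.2.1]oct-6-ene-2-carboxylate (racemic stereoisomer mixture) | COC(=O)C1C(=O)C(C)C2C=CC1(C)O2
F6 | step 3 | methyl 5-hydroxy-2,6-dimethyl-7-oxocyclohepta-1,3-diene-1-carboxylate (stereoisomer mixture) | COC(=O)C1=C(C)C=CC(O)C(C)C1=O
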